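**Plan**
- Retrosynthesis: the two interflavan bonds, C4(top)–C8(middle) and C4(middle)–C8(lower), are cut last. This gives a (2S)-flavan-4-ol and two copies of one monomer, 5,7,4'-tri-O-benzyl-epiafzelechin. Ring C of the monomer is cut at O1–C8a and C2–C3, giving 4-(benzyloxy)benzaldehyde and a 2-fluoro-4,6-bis(benzyloxy)benzyl unit whose C3 is a 2-silyl-1,3-dithiane carbon.
- Enabling feature: ring A is a phloroglucinol ring, so O5 and O7 both sit meta to C8a and do not deactivate a C8a–F bond toward an alkoxide. C3 is a carbinol carbon that can be carried at the ketone level as a dithiane carbanion. One fluoride-triggered annulation therefore joins C2–C3 and then O1–C8a.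
- Forward: ring A fluoride → silyl dithiane → ring C annulation → flavan-3-one → cis-flavan-3-ol. This monomer serves as the lower unit and, after oxidation at C4, as the middle unit (4β→8 dimer). The top unit, built from a chromone, is joined last, followed by global hydrogenolysis.
- Stereochemistry: the dithiane leaves a C3 ketone with an epimerisable C2, so one transfer hydrogenation with dynamic kinetic resolution sets C2 and C3 (2R,3R, cis) of both flavan-3-ol units. C4 of the middle unit is relayed (attack anti to 3-OH and 2-aryl). C2 of the top unit comes from an asymmetric conjugate addition, and its C4 is relayed (attack anti to 2-aryl).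

Key step: step 6

Remark: step 8 is written for whichever ligand antipode gives 16, to be checked in a first run. The sense of induction in step 12 is assigned by analogy (cyclic enones); the ligand antipode would be exchanged if a first run showed the opposite sense.
Remark: compounds 12–15 are racemic at C2 by design; this centre is set in step 8.

**Step 1**
Reactants: 1 1,3,5-trifluorobenzene
Product: 3 1,3-bis(benzyloxy)-5-fluorobenzene, via 1-(benzyloxy)-3,5-difluorobenzene 2 (not isolated)
Conditions: BnOH (2.05 equiv), NaH (2.1 equiv), NMP, 0 °C → 80 °C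
Reagents that add atoms: benzyl alcohol, OCc1ccccc1
Why: Two successive SNAr reactions of sodium benzyloxide; each benzyloxy group makes the remaining C–F bonds less reactive, so two equivalents should stop at the bis-ether.

**Step 2**
Reactants: 3 1,3-bis(benzyloxy)-5-fluorobenzene
Product: 5 2,4-bis(benzyloxy)-6-fluorobenzaldehyde, via aryl iminium salt 4 (not isolated)
Conditions: POCl3 (1.2 equiv), DMF, 0 °C → 50 °C; then ice water
Reagents that add atoms: N,N-dimethylformamide, CN(C)C=O; water, O
Why: Vilsmeier–Haack formylation should occur para to one benzyloxy group and ortho to the other, next to the small fluorine, and not at the more hindered position between the two benzyloxy groups.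

**Step 3**
Reactants: 5 2,4-bis(benzyloxy)-6-fluorobenzaldehyde
Product: 6 [2,4-bis(benzyloxy)-6-fluorophenyl]methanol
Conditions: NaBH4, THF/MeOH, 0 °C
Reagents that add atoms: none
Why: Borohydride reduction of an aryl aldehyde; aryl fluoride and benzyl ethers are inert.

**Step 4**
Reactants: 6 [2,4-bis(benzyloxy)-6-fluorophenyl]methanol
Product: 7 1,5-bis(benzyloxy)-2-(bromomethyl)-3-fluorobenzene
Conditions: PBr3 (0.4 equiv), Et2O, −20 °C → 0 °C; used at once without chromatography
Reagents that add atoms: phosphorus tribromide, BrP(Br)Br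
Why: Bromide displaces the phosphite ester of the benzylic alcohol; the labile electron-rich bromide is taken on directly.

**Step 5**
Reactants: 7 1,5-bis(benzyloxy)-2-(bromomethyl)-3-fluorobenzene; 8 2-(trimethylsilyl)-1,3-dithiane
Product: 10 {2-[2,4-bis(benzyloxy)-6-fluorobenzyl]-1,3-dithian-2-yl}trimethylsilane, via 2-lithio-2-(trimethylsilyl)-1,3-dithiane 9 (not isolated)
Conditions: 8, n-BuLi (1.05 equiv), THF, −30 °C → 0 °C; then 7, −78 °C → 0 °C
Reagents that add atoms: none
Why: Corey–Seebach alkylation of the lithiated silyl dithiane (the future C3) with the benzylic bromide; the butyllithium is consumed before the fluoroarene is added, so the acidic ring C–H next to fluorine is not metalated.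

**Step 6**
Reactants: 10 {2-[2,4-bis(benzyloxy)-6-fluorobenzyl]-1,3-dithian-2-yl}trimethylsilane; 11 4-(benzyloxy)benzaldehyde
Product: 14 rac-5,7-bis(benzyloxy)-2-[4-(benzyloxy)phenyl]spiro[chromane-3,2'-[1,3]dithiane], via caesium alkoxide 12 (not isolated), via trimethylsilyl ether 13 (not isolated)
Conditions: 11 (1.1 equiv), CsF (0.2 equiv), 18-crown-6 (0.2 equiv), THF/DMPU (4:1), 4 Å molecular sieves, 25 °C; then 70 °C
Reagents that add atoms: none
Why: Proposed new method: fluoride attacks silicon of 10 and releases the dithiane-stabilised C3 carbanion, which adds to aldehyde 11 (C2–C3); alkoxide 12 is silylated by a further molecule of 10, which carries the chain and leaves silyl ether 13 as the resting state. On warming, fluoride reversibly unmasks O1, which closes on C8a by intramolecular SNAr (6-exo-trig addition–elimination), and the fluoride expelled from C8a re-enters the cycle, so the only by-product is fluorotrimethylsilane. The closest known reaction types are the fluoride- or phenoxide-catalysed 1,2-addition of 2-silyl-1,3-dithianes to aldehydes, anion relay chemistry of silyl dithianes, the fluoride-catalysed condensation of silyl ethers with aryl fluorides used for poly(aryl ether)s, and alkoxide cyclisations of 3-(2-fluoroaryl)propanols to chromans. C2 is formed without control on purpose, because it becomes epimerisable in ketone 15 and is fixed together with C3 in step 8. The step needs C–Si activation without a strong base (so that the C8–H between fluorine and O7 is not metalated and no aryne forms) and ring closure faster than retro-addition; the catalytic fluoride, the meta relation of O5 and O7 to C8a, and the Thorpe–Ingold effect of the dithiane ring are meant to secure this.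

**Step 7**
Reactants: 14 rac-5,7-bis(benzyloxy)-2-[4-(benzyloxy)phenyl]spiro[chromane-3,2'-[1,3]dithiane]
Product: 15 rac-5,7-bis(benzyloxy)-2-[4-(benzyloxy)phenyl]chroman-3-one
Conditions: MeI (10 equiv), CaCO3 (5 equiv), MeCN/H2O (9:1), 45 °C
Reagents that add atoms: water, O
Why: Alkylative dithioketal hydrolysis (S-methylation, then hydrolysis of the thionium ion); the neutral, non-oxidising conditions should spare the electron-rich rings and the enolisable ketone.

**Step 8**
Reactants: 15 rac-5,7-bis(benzyloxy)-2-[4-(benzyloxy)phenyl]chroman-3-one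
Product: 16 (2R,3R)-5,7-bis(benzyloxy)-2-[4-(benzyloxy)phenyl]chroman-3-ol (5,7,4'-tri-O-benzyl-epiafzelechin)
Conditions: RuCl(TsDPEN)(p-cymene) (2 mol %, antipode giving the 2R,3R configuration), HCO2H/Et3N (5:2), DMF, 40 °C, argon
Reagents that add atoms: none
Why: Asymmetric transfer hydrogenation with dynamic kinetic resolution: C2–H (α-keto, benzylic, α-oxygenated) should racemise through the enol faster than the chiral hydride reduces the matched enantiomer, and hydride delivery to C3 anti to the 2-aryl group gives the 2,3-cis (2R,3R) alcohol.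

**Step 9**
Reactants: 16 (2R,3R)-5,7-bis(benzyloxy)-2-[4-(benzyloxy)phenyl]chroman-3-ol
Product: 17 (2R,3R,4S)-5,7-bis(benzyloxy)-2-[4-(benzyloxy)phenyl]-4-(2-ethoxyethoxy)chroman-3-ol
Conditions: DDQ (2.0 equiv), 2-ethoxyethanol (5 equiv), CH2Cl2, 25 °C
Reagents that add atoms: 2-ethoxyethanol, CCOCCO
Why: DDQ benzylic oxidation at C4 (hydride abstraction gives a cation stabilised by O5, O7 and O1), and the alcohol adds anti to the 3-OH group (4β).

**Step 10**
Reactants: 17 (2R,3R,4S)-5,7-bis(benzyloxy)-2-[4-(benzyloxy)phenyl]-4-(2-ethoxyethoxy)chroman-3-ol; 16 (2R,3R)-5,7-bis(benzyloxy)-2-[4-(benzyloxy)phenyl]chroman-3-ol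
Product: 18 5,7,4'-tri-O-benzyl-epiafzelechin-(4β→8)-5,7,4'-tri-O-benzyl-epiafzelechin (upper unit 2,3-cis-3,4-trans)
Conditions: 16 (4 equiv), TMSOTf (0.1 equiv), CH2Cl2, −78 °C; surplus 16 recovered
Reagents that add atoms: none
Why: Friedel–Crafts-type proanthocyanidin coupling: the Lewis acid ionises the C4 ether, and C8 of 16 (more accessible than C6, which lies between two benzyloxy groups) attacks the cation from the face anti to the 3-OH and 2-aryl groups, giving the 3,4-trans bond.

**Step 11**
Reactants: 19 7-hydroxy-4H-chromen-4-one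
Product: 20 7-(benzyloxy)-4H-chromen-4-one
Conditions: BnBr (1.2 equiv), K2CO3 (1.5 equiv), acetone, reflux
Reagents that add atoms: benzyl bromide, BrCc1ccccc1
Why: Williamson ether synthesis on the acidic 7-hydroxyl group.

**Step 12**
Reactants: 20 7-(benzyloxy)-4H-chromen-4-one; 21 [4-(benzyloxy)phenyl]boronic acid
Product: 22 (2S)-7-(benzyloxy)-2-[4-(benzyloxy)phenyl]chroman-4-one
Conditions: 21 (2 equiv), Pd(OCOCF3)2 (5 mol %), (R)-t-BuPyOx (6 mol %), NH4PF6 (30 mol %), H2O (5 equiv), ClCH2CH2Cl, 60 °C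
Reagents that add atoms: none
Why: Palladium-catalysed asymmetric conjugate addition of an arylboronic acid to a chromone with a pyridine-oxazoline ligand; the ligand shields one face of the enone during aryl insertion and sets C2.

**Step 13**
Reactants: 22 (2S)-7-(benzyloxy)-2-[4-(benzyloxy)phenyl]chroman-4-one
Product: 23 (2S,4S)-7-(benzyloxy)-2-[4-(benzyloxy)phenyl]chroman-4-ol
Conditions: NaBH4, THF/MeOH, 0 °C
Reagents that add atoms: none
Why: Borohydride reduction should give mainly the 2,4-cis alcohol; the C4 configuration is lost on ionisation in step 14, and the cold, brief conditions avoid ring opening at C2.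

**Step 14**
Reactants: 23 (2S,4S)-7-(benzyloxy)-2-[4-(benzyloxy)phenyl]chroman-4-ol; 18 5,7,4'-tri-O-benzyl-epiafzelechin-(4β→8)-5,7,4'-tri-O-benzyl-epiafzelechin
Product: 24 octa-O-benzyl ether of the target [(2S)-7,4'-bis(benzyloxy)flavan-(4β→8)-tri-O-benzyl-epiafzelechin-(4β→8)-tri-O-benzyl-epiafzelechin, top unit 2,4-trans]
Conditions: 23 (1.0 equiv), 18 (1.0 equiv), TMSOTf (0.2 equiv), 4 Å molecular sieves, CH2Cl2, −78 °C → −40 °C
Reagents that add atoms: none
Why: Friedel–Crafts-type arylation: the Lewis acid ionises the flavan-4-ol to a cation stabilised by O7 and O1, which should be attacked by C8 of the upper unit of 18 (the most accessible free nucleophilic position) anti to the 2-aryl group, giving the 2,4-trans bond.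

**Step 15**
Reactants: 24 octa-O-benzyl ether of the target
Product: 25 target, (2S)-7,4'-dihydroxyflavan-(4β→8)-epiafzelechin-(4β→8)-epiafzelechin (CNP0257624.1)
Conditions: H2 (1 atm), 20% Pd(OH)2/C, THF/MeOH/H2O (20:1:1), 25 °C
Reagents that add atoms: none
Why: Hydrogenolysis of the eight benzyl ethers under mild conditions that should leave the ring C ethers and the diarylmethine interflavan bonds intact.

**Compound list**
1 | 1,3,5-trifluorobenzene | Fc1cc(F)cc(F)c1 | starting material
2 | 1-(benzyloxy)-3,5-difluorobenzene | Fc1cc(F)cc(OCc2ccccc2)c1 | intermediate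
3 | 1,3-bis(benzyloxy)-5-fluorobenzene | Fc1cc(OCc2ccccc2)cc(OCc2ccccc2)c1 | intermediate
4 | {[2,4-bis(benzyloxy)-6-fluorophenyl]methylidene}dimethylammonium dichlorophosphate | C[N+](C)=Cc1c(F)cc(OCc2ccccc2)cc1OCc1ccccc1.[O-]P(Cl)(Cl)=O | intermediate
5 | 2,4-bis(benzyloxy)-6-fluorobenzaldehyde | O=Cc1c(F)cc(OCc2ccccc2)cc1OCc1ccccc1 | intermediate
6 | [2,4-bis(benzyloxy)-6-fluorophenyl]methanol | OCc1c(F)cc(OCc2ccccc2)cc1OCc1ccccc1 | intermediate
7 | 1,5-bis(benzyloxy)-2-(bromomethyl)-3-fluorobenzene | BrCc1c(F)cc(OCc2ccccc2)cc1OCc1ccccc1 | intermediate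
8 | 2-(trimethylsilyl)-1,3-dithiane | C[Si](C)(C)C1SCCCS1 | starting material
9 | 2-lithio-2-(trimethylsilyl)-1,3-dithiane | [Li]C1([Si](C)(C)C)SCCCS1 | intermediate
10 | {2-[2,4-bis(benzyloxy)-6-fluorobenzyl]-1,3-dithian-2-yl}trimethylsilane | C[Si](C)(C)C1(Cc2c(F)cc(OCc3ccccc3)cc2OCc2ccccc2)SCCCS1 | intermediate
11 | 4-(benzyloxy)benzaldehyde | O=Cc1ccc(OCc2ccccc2)cc1 | starting material
12 | caesium [4-(benzyloxy)phenyl]{2-[2,4-bis(benzyloxy)-6-fluorobenzyl]-1,3-dithian-2-yl}methanolate (racemic) | [Cs+].[O-]C(c1ccc(OCc2ccccc2)cc1)C1(Cc2c(F)cc(OCc3ccccc3)cc2OCc2ccccc2)SCCCS1 | intermediate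
13 | O-trimethylsilyl ether of the alcohol of 12 (racemic) | C[Si](C)(C)OC(c1ccc(OCc2ccccc2)cc1)C1(Cc2c(F)cc(OCc3ccccc3)cc2OCc2ccccc2)SCCCS1 | intermediate
14 | rac-5,7-bis(benzyloxy)-2-[4-(benzyloxy)phenyl]spiro[chromane-3,2'-[1,3]dithiane] | C(c1ccccc1)Oc1cc(OCc2ccccc2)c2c(c1)OC(c1ccc(OCc3ccccc3)cc1)C1(C2)SCCCS1 | intermediate
15 | rac-5,7-bis(benzyloxy)-2-[4-(benzyloxy)phenyl]chroman-3-one | O=C1Cc2c(OCc3ccccc3)cc(OCc3ccccc3)cc2OC1c1ccc(OCc2ccccc2)cc1 | intermediate
16 | (2R,3R)-5,7-bis(benzyloxy)-2-[4-(benzyloxy)phenyl]chroman-3-ol | C(c1ccccc1)Oc1cc(OCc2ccccc2)c2c(c1)O[C@H](c1ccc(OCc3ccccc3)cc1)[C@H](O)C2 | intermediate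
17 | (2R,3R,4S)-5,7-bis(benzyloxy)-2-[4-(benzyloxy)phenyl]-4-(2-ethoxyethoxy)chroman-3-ol | C(c1ccccc1)Oc1cc(OCc2ccccc2)c2c(c1)O[C@H](c1ccc(OCc3ccccc3)cc1)[C@H](O)[C@H]2OCCOCC | intermediate
18 | 5,7,4'-tri-O-benzyl-epiafzelechin-(4β→8)-5,7,4'-tri-O-benzyl-epiafzelechin | C(c1ccccc1)Oc1cc(OCc2ccccc2)c2c(c1)O[C@H](c1ccc(OCc3ccccc3)cc1)[C@H](O)[C@H]2c1c(OCc2ccccc2)cc(OCc2ccccc2)c2c1O[C@H](c1ccc(OCc3ccccc3)cc1)[C@H](O)C2 | intermediate
19 | 7-hydroxy-4H-chromen-4-one | O=c1ccoc2cc(O)ccc12 | starting material
20 | 7-(benzyloxy)-4H-chromen-4-one | O=c1ccoc2cc(OCc3ccccc3)ccc12 | intermediate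
21 | [4-(benzyloxy)phenyl]boronic acid | OB(O)c1ccc(OCc2ccccc2)cc1 | starting material
22 | (2S)-7-(benzyloxy)-2-[4-(benzyloxy)phenyl]chroman-4-one | C(c1ccccc1)Oc1ccc([C@@H]2CC(=O)c3ccc(OCc4ccccc4)cc3O2)cc1 | intermediate
23 | (2S,4S)-7-(benzyloxy)-2-[4-(benzyloxy)phenyl]chroman-4-ol | C(c1ccccc1)Oc1ccc([C@@H]2C[C@H](O)c3ccc(OCc4ccccc4)cc3O2)cc1 | intermediate
24 | octa-O-benzyl ether of the target | C(c1ccccc1)Oc1ccc([C@@H]2C[C@@H](c3c(OCc5ccccc5)cc(OCc5ccccc5)c4c3O[C@H](c3ccc(OCc5ccccc5)cc3)[C@H](O)[C@H]4c3c(OCc5ccccc5)cc(OCc5ccccc5)c4c3O[C@H](c3ccc(OCc5ccccc5)cc3)[C@H](O)C4)c3ccc(OCc5ccccc5)cc3O2)cc1 | intermediate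
25 | (2S)-7,4'-dihydroxyflavan-(4β→8)-epiafzelechin-(4β→8)-epiafzelechin (CNP0257624.1) | Oc1ccc([C@@H]2C[C@@H](c3c(O)cc(O)c4c3O[C@H](c3ccc(O)cc3)[C@H](O)[C@H]4c3c(O)cc(O)c4c3O[C@H](c3ccc(O)cc3)[C@H](O)C4)c3ccc(O)cc3O2)cc1 | target

**Count**
Total steps: 15. Longest linear sequence: 12 steps (steps 1–10, 14, 15).

**Steps most likely to fail**

Step 6 (bears the label "Proposed new method:"). The carbanion may be lost to protodesilylation by traces of water. The alkoxide may revert to aldehyde and dithiane anion at the temperature needed for ring closure. The SNAr at the non-activated C–F bond may stall. The fallback uses known chemistry, sets out from 5 and 11, and comes back at 15; it closes ring C through O1–C2 and C3–C4 instead. Aldehyde 5 with KOH in aqueous DMSO (SNAr of the formyl-activated fluoride) gives 2,4-bis(benzyloxy)-6-hydroxybenzaldehyde F1. Aldehyde 11 with nitromethane (NH4OAc, AcOH, heat) gives 1-(benzyloxy)-4-[(E)-2-nitroethenyl]benzene F2. F1 and F2 with DABCO in MeCN undergo oxa-Michael addition and Henry condensation to the racemic 3-nitro-2H-chromene F3. NaBH4 reduces the nitroalkene to the 3-nitrochromane F4, and a Nef reaction (NaOMe, then buffered aqueous TiCl3) gives ketone 15.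

Step 8. Racemisation at C2 may be slower than reduction, which would give only a kinetic resolution, and facial selectivity may be poor. The fallback sets out from 15 and comes back at 16. LiBH(s-Bu)3 in THF at −78 °C reduces the ketone anti to the 2-aryl group to the racemic cis-alcohol F5. Esterification with (S)-2-methoxy-2-phenylacetic acid (DCC, DMAP) and chromatographic separation of the diastereomers gives the (2R,3R)-flavan-3-yl (S)-2-methoxy-2-phenylacetate F6. Saponification (K2CO3, MeOH/THF) returns 16.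

Step 14. Site selectivity among the three free nucleophilic ring positions of 18 may be poor. The 2,4-trans preference may be lost. The cation may drain to the flav-3-ene by proton loss, and the existing interflavan bond may be cleaved by acid. The fallback reverses the order of bond formation by orthogonal activation; it sets out from 17 and comes back at 24. Compound 17 with 2,6-dimethylbenzenethiol and BF3·OEt2 at −78 °C gives the 4β-(2,6-dimethylphenylsulfanyl) derivative of 16, F7. F7 (in excess) and 23 with BF3·OEt2 at −78 °C give the top–middle 4β→8 adduct with the thioether still at C4, F8. Thiophilic activation of F8 with AgBF4 in THF at 0 °C in the presence of excess 16 forms the middle–lower bond and gives 24.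

**Further compounds**
F1 | step 6 | 2,4-bis(benzyloxy)-6-hydroxybenzaldehyde | O=Cc1c(O)cc(OCc2ccccc2)cc1OCc1ccccc1
F2 | step 6 | 1-(benzyloxy)-4-[(E)-2-nitroethenyl]benzene | [O-][N+](=O)/C=C/c1ccc(OCc2ccccc2)cc1
F3 | step 6 | rac-5,7-bis(benzyloxy)-2-[4-(benzyloxy)phenyl]-3-nitro-2H-chromene | [O-][N+](=O)C1=Cc2c(OCc3ccccc3)cc(OCc3ccccc3)cc2OC1c1ccc(OCc2ccccc2)cc1
F4 | step 6 | 5,7-bis(benzyloxy)-2-[4-(benzyloxy)phenyl]-3-nitrochromane (racemic, both diastereomers) | [O-][N+](=O)C1Cc2c(OCc3ccccc3)cc(OCc3ccccc3)cc2OC1c1ccc(OCc2ccccc2)cc1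
F5 | step 8 | racemic cis-5,7-bis(benzyloxy)-2-[4-(benzyloxy)phenyl]chroman-3-ol (both enantiomers) | C(c1ccccc1)Oc1cc(OCc2ccccc2)c2c(c1)O[C@H](c1ccc(OCc3ccccc3)cc1)[C@H](O)C2.C(c1ccccc1)Oc1cc(OCc2ccccc2)c2c(c1)O[C@@H](c1ccc(OCc3ccccc3)cc1)[C@@H](O)C2
F6 | step 8 | (2R,3R)-5,7-bis(benzyloxy)-2-[4-(benzyloxy)phenyl]chroman-3-yl (S)-2-methoxy-2-phenylacetate | C(c1ccccc1)Oc1cc(OCc2ccccc2)c2c(c1)O[C@H](c1ccc(OCc3ccccc3)cc1)[C@H](OC(=O)[C@@H](OC)c1ccccc1)C2
F7 | step 14 | 4β-(2,6-dimethylphenylsulfanyl) derivative of 16 (2,3-cis-3,4-trans) | C(c1ccccc1)Oc1cc(OCc2ccccc2)c2c(c1)O[C@H](c1ccc(OCc3ccccc3)cc1)[C@H](O)[C@H]2Sc1c(C)cccc1C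
F8 | step 14 | (2S)-7,4'-bis(benzyloxy)flavan-(4β→8)-[4β-(2,6-dimethylphenylsulfanyl)-5,7,4'-tri-O-benzyl-epiafzelechin] | C(c1ccccc1)Oc1ccc([C@@H]2C[C@@H](c3c(OCc5ccccc5)cc(OCc5ccccc5)c4c3O[C@H](c3ccc(OCc5ccccc5)cc3)[C@H](O)[C@H]4Sc3c(C)cccc3C)c3ccc(OCc5ccccc5)cc3O2)cc1
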